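**Plan**

- Numbering: chromane O1, C2, C3, C4, C4a, C5–C8, C8a (OMe on C6, methyl on C8, ring A is the benzene ring); side chain C1'–C9' counted from C2, with C9' the carboxyl carbon.
- Cuts, in retrosynthetic order: the acid from its methyl ester; C2'–C3' (B-alkyl Suzuki–Miyaura), giving a 2-vinylchromane and a C3'–C9' iodo-dienoate; in that fragment C7'=C8' (Still–Gennari) and the C4'–CH3 and C3'–I bonds (carboalumination–iodination of pent-4-yn-1-ol); in the chromane O1–C2 and C3–C4.
- Enabling feature: O1–C8a–C4a–C4 is the o-quinone methide of 4-methoxy-2-methylphenol (an oxa-diene), and C2 with its methyl, C3, C1' and C2' is isoprene. Isoprene reacts through its methyl-bearing double bond and keeps the other as the C1'=C2' vinyl handle.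
- Forward order: ring A is bought; C4 is added by ortho-formylation and reduction; the dihydropyran ring closes in an acid-catalysed hetero-[4+2] cycloaddition; the chain is joined by hydroboration and Suzuki coupling with the separately made iodo-enoate; saponification ends the route.
- Stereochemistry: C2 comes from the chiral counter-anion of the Brønsted acid in the cycloaddition and is a quaternary ether carbon that nothing touches afterwards. C3'=C4' (E) comes from syn-carboalumination and retentive iodinolysis and coupling. C7'=C8' (Z) comes from the Still–Gennari olefination.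

Key step: step 3

Assumption: one enantiomer of the acid catalyst is taken to deliver the (S)-vinylchromane; the sense of induction cannot be predicted for this new substrate pair, and that enantiomer would be assigned by a test reaction.

**Route**

Step 1
Reactants: 1 4-methoxy-2-methylphenol
Product: 2 2-hydroxy-5-methoxy-3-methylbenzaldehyde
Conditions: MgCl2, Et3N, (CH2O)n, MeCN, reflux
Reagents that add atoms: paraformaldehyde (as formaldehyde), C=O
Why: Casnati–Skattebøl ortho-formylation, in which the magnesium phenoxide of 1 delivers formaldehyde to the only free ortho position (the other ortho carbon carries the methyl group and the para carbon the methoxy group) and the resulting benzylic alkoxide is oxidised to the aldehyde by hydride transfer to a second formaldehyde.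

Step 2
Reactants: 2 2-hydroxy-5-methoxy-3-methylbenzaldehyde
Product: 3 2-(hydroxymethyl)-4-methoxy-6-methylphenol
Conditions: NaBH4, THF/MeOH, 0 °C
Reagents that add atoms: none
Why: Chemoselective borohydride reduction of the aryl aldehyde should give the salicyl alcohol, which is worked up near neutral pH and kept cold because it is the latent o-quinone methide.

Step 3
Reactants: 3 2-(hydroxymethyl)-4-methoxy-6-methylphenol; 4 isoprene (2-methylbuta-1,3-diene)
Product: 6 (S)-6-methoxy-2,8-dimethyl-2-vinylchromane, via o-quinone methide 5 (not isolated)
Conditions: 3,3'-bis(2,4,6-triisopropylphenyl)-1,1'-binaphthyl-2,2'-diyl N-(trifluoromethanesulfonyl)phosphoramide (10 mol%, using the enantiomer that gives the (S)-vinylchromane), 4 (10 equiv), 5 Å molecular sieves, toluene, 0 °C to rt, sealed vessel, slow addition of 3; Et3N quench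
Reagents that add atoms: none
Why: Proposed new method: the strong chiral acid protonates the benzylic hydroxyl of 3 and, helped by electron release from the ortho oxygen, expels water to give o-quinone methide 5, which stays hydrogen-bonded to the phosphoramide anion as a tight ion pair in toluene. The CH2 terminus of the 1,1-disubstituted double bond of 4 then adds to the exocyclic methylene (C3–C4), and the tertiary allylic cation character that develops at the methyl-bearing carbon is quenched by the phenolic oxygen (O1–C2), so that the event is an asynchronous, inverse-electron-demand oxa-[4+2] cycloaddition that restores the aromatic ring. The nearest known reactions are the thermal, racemic cycloaddition of o-quinone methides with isoprene and the enantioselective, chiral phosphoric acid or N-triflyl phosphoramide catalysed cycloadditions of o-quinone methides with styrenes and enol ethers; what has not been shown is enantiocontrol with an unactivated 1,3-diene. The dihydropyran ring is closed by this intermolecular [4+2] mode, the last bond being made by the oxygen at the near terminus of the allyl cation in a six-membered closure (the far terminus would demand an eight-membered ring). C2 is the only new stereocentre and is set by the chiral counter-anion, which sits on the very oxygen that forms the O1–C2 bond and should therefore shield one face of the alkene (or of the allyl cation) within its 3,3'-aryl pocket. The step needs site selectivity for the methyl-bearing over the monosubstituted double bond and oxygen attachment at the tertiary carbon, both secured by the stability of the tertiary allylic cation, and it needs the quinone methide to be trapped faster than it self-condenses, which the excess of diene, slow addition of 3 and the electron-rich, less electrophilic methoxy-substituted ring favour.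

Step 4
Reactants: 7 pent-4-yn-1-ol
Product: 9 (E)-5-iodo-4-methylpent-4-en-1-ol, via alkenylalane 8 (not isolated)
Conditions: AlMe3 (3 equiv), Cp2ZrCl2 (bis(cyclopentadienyl)zirconium dichloride, 0.25 equiv), CH2Cl2, 0 °C to rt; then I2, THF, −30 to 0 °C; aq. K2CO3 work-up
Reagents that add atoms: trimethylaluminium, C[Al](C)C; iodine, II
Why: Zirconium-catalysed carboalumination (Negishi) adds methyl and aluminium syn across the terminal alkyne, with methyl on the internal carbon, after the hydroxyl has been capped as its aluminium alkoxide, and iodinolysis of the C–Al bond with retention fixes the (E)-geometry of the future C3'=C4' bond.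

Step 5
Reactants: 9 (E)-5-iodo-4-methylpent-4-en-1-ol
Product: 10 (E)-5-iodo-4-methylpent-4-enal
Conditions: Dess–Martin periodinane, CH2Cl2, 0 °C to rt
Reagents that add atoms: none
Why: Dess–Martin oxidation should stop cleanly at the aldehyde under near-neutral conditions that leave the vinyl iodide and its geometry untouched.

Step 6
Reactants: 10 (E)-5-iodo-4-methylpent-4-enal; 11 methyl 2-[bis(2,2,2-trifluoroethoxy)phosphoryl]propanoate
Product: 12 methyl (2Z,6E)-7-iodo-2,6-dimethylhepta-2,6-dienoate
Conditions: KN(SiMe3)2, 18-crown-6, THF, −78 °C
Reagents that add atoms: none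
Why: Still–Gennari olefination, in which the potassium anion of the electron-poor bis(trifluoroethyl) phosphonate adds to the aldehyde under kinetic control and the fast, irreversible collapse of the adduct in the presence of the crown ether should deliver the (Z)-trisubstituted enoate (ester cis to the chain), the vinyl iodide being inert to the base at this temperature.

Step 7
Reactants: 6 (S)-6-methoxy-2,8-dimethyl-2-vinylchromane; 12 methyl (2Z,6E)-7-iodo-2,6-dimethylhepta-2,6-dienoate
Product: 14 methyl (2Z,6E)-9-[(2R)-6-methoxy-2,8-dimethylchroman-2-yl]-2,6-dimethylnona-2,6-dienoate, via alkylborane 13 (not isolated)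
Conditions: 9-borabicyclo[3.3.1]nonane (9-BBN), THF, 0 °C to rt; then 12, PdCl2(dppf) (dppf = 1,1'-bis(diphenylphosphino)ferrocene, 5 mol%), AsPh3, Cs2CO3, DMF/THF/H2O, rt
Reagents that add atoms: none
Why: Anti-Markovnikov hydroboration of the monosubstituted vinyl group by the bulky borane places boron on C2', and the B-alkyl Suzuki–Miyaura coupling of this primary alkylborane with the (E)-vinyl iodide should form C2'–C3' with retention of olefin geometry under base mild enough for the methyl ester, while the quaternary centre is not involved and changes its descriptor from S to R only because the CIP ranking of its substituents changes.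

Step 8
Reactants: 14 methyl (2Z,6E)-9-[(2R)-6-methoxy-2,8-dimethylchroman-2-yl]-2,6-dimethylnona-2,6-dienoate
Product: 15 (2Z,6E)-9-[(2R)-6-methoxy-2,8-dimethylchroman-2-yl]-2,6-dimethylnona-2,6-dienoic acid
Conditions: LiOH, THF/MeOH/H2O, rt to 40 °C; then 1 M HCl to pH 3, 0 °C
Reagents that add atoms: lithium hydroxide, [Li+].[OH-]
Why: Saponification (acyl–oxygen cleavage by hydroxide) followed by mild acidification should free the acid, since the aryl ethers, the quaternary ether centre and both trisubstituted olefins tolerate aqueous LiOH near room temperature.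

**Compound list**

1 | 4-methoxy-2-methylphenol | COc1ccc(O)c(C)c1 | starting material
2 | 2-hydroxy-5-methoxy-3-methylbenzaldehyde | COc1cc(C)c(O)c(C=O)c1 | intermediate
3 | 2-(hydroxymethyl)-4-methoxy-6-methylphenol | COc1cc(C)c(O)c(CO)c1 | intermediate
4 | isoprene (2-methylbuta-1,3-diene) | C=CC(C)=C | starting material
5 | 4-methoxy-2-methyl-6-methylidenecyclohexa-2,4-dien-1-one (o-quinone methide) | COC1=CC(=C)C(=O)C(C)=C1 | intermediate (not isolated)
6 | (S)-6-methoxy-2,8-dimethyl-2-vinylchromane, i.e. (2S)-2-ethenyl-6-methoxy-2,8-dimethyl-3,4-dihydro-2H-chromene | COc1cc(C)c2c(c1)CC[C@@](C)(C=C)O2 | intermediate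
7 | pent-4-yn-1-ol | C#CCCCO | starting material
8 | dimethylaluminium (E)-5-(dimethylalumanyl)-4-methylpent-4-en-1-olate (alkenylalane) | C[Al](C)/C=C(\C)CCCO[Al](C)C | intermediate (not isolated)
9 | (E)-5-iodo-4-methylpent-4-en-1-ol | OCCC/C(C)=C/I | intermediate
10 | (E)-5-iodo-4-methylpent-4-enal | O=CCC/C(C)=C/I | intermediate
11 | methyl 2-[bis(2,2,2-trifluoroethoxy)phosphoryl]propanoate | COC(=O)C(C)P(=O)(OCC(F)(F)F)OCC(F)(F)F | starting material
12 | methyl (2Z,6E)-7-iodo-2,6-dimethylhepta-2,6-dienoate | COC(=O)/C(C)=C\CC/C(C)=C/I | intermediate
13 | 9-{2-[(2R)-6-methoxy-2,8-dimethylchroman-2-yl]ethyl}-9-borabicyclo[3.3.1]nonane (alkylborane) | COc1cc(C)c2c(c1)CC[C@@](C)(CCB3C4CCCC3CCC4)O2 | intermediate (not isolated)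
14 | methyl (2Z,6E)-9-[(2R)-6-methoxy-2,8-dimethylchroman-2-yl]-2,6-dimethylnona-2,6-dienoate | COc1cc(C)c2c(c1)CC[C@@](C)(CC/C=C(\C)CC/C=C(/C)C(=O)OC)O2 | intermediate
15 | (2Z,6E)-9-[(2R)-6-methoxy-2,8-dimethylchroman-2-yl]-2,6-dimethylnona-2,6-dienoic acid | COc1cc(C)c2c(c1)CC[C@@](C)(CC/C=C(\C)CC/C=C(/C)C(=O)O)O2 | target

**Step count and risks**

Total: 8 steps. Longest linear sequence: 5 steps (steps 1, 2, 3, 7, 8; the fragment branch 4, 5, 6, 7, 8 is equally long).

Risk 1, step 3 (the proposed new method). The chiral anion may not tell apart the two faces of a small hydrocarbon diene that offers no hydrogen-bond handle, so the chromane could form with poor enantioselectivity. Ionisation of the primary benzylic alcohol may also be slow enough for self-condensation of the quinone methide and acid-driven oligomerisation of the diene to compete. The tertiary allylic aryl ether of the product could re-ionise under the acid and lose enantiopurity. The fallback uses known chemistry, a palladium-catalysed asymmetric allylic O-alkylation of the phenol (Tsuji–Trost type) that makes the same O1–C2 bond and the same 2-methyl-2-vinyl centre. It sets out from aldehyde 2 and comes back to the route at 6. Claisen–Schmidt condensation of 2 with acetone (aq. NaOH, rt) should give (E)-4-(2-hydroxy-5-methoxy-3-methylphenyl)but-3-en-2-one F1. Hydrogenation of the enone double bond (H2, Pd/C, EtOAc) leads to 4-(2-hydroxy-5-methoxy-3-methylphenyl)butan-2-one F2. Horner–Wadsworth–Emmons olefination with triethyl phosphonoacetate (NaH in excess, THF) and removal of the minor Z isomer furnishes ethyl (E)-5-(2-hydroxy-5-methoxy-3-methylphenyl)-3-methylpent-2-enoate F3. Reduction with i-Bu2AlH (CH2Cl2, −78 °C) gives (E)-5-(2-hydroxy-5-methoxy-3-methylphenyl)-3-methylpent-2-en-1-ol F4. Acylation of the primary allylic hydroxyl in preference to the hindered, 2,6-disubstituted phenol (ClCO2Me, pyridine, CH2Cl2, −20 °C) gives (E)-5-(2-hydroxy-5-methoxy-3-methylphenyl)-3-methylpent-2-en-1-yl methyl carbonate F5. Ionisation of F5 with a zerovalent palladium source, Pd2(dba)3·CHCl3 (dba = dibenzylideneacetone), and one enantiomer of N,N'-(cyclohexane-1,2-diyl)bis[2-(diphenylphosphino)benzamide] in CH2Cl2 with AcOH lets the phenol attack the more substituted terminus of the π-allyl complex. The six-membered ring closes to 6, the ligand enantiomer being chosen to give the (S)-chromane.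

Risk 2, step 7. Transmetalation of the alkylborane may be slow, so that protodeboronation and β-hydride elimination compete, or the aqueous base may attack the enoate (hydrolysis, drift of the Z double bond) during a sluggish coupling. The fallback replaces boron by zinc in a base-free Negishi coupling; it sets out from 6 and comes back at 14. Alkylborane 13, made from 6 as before, is oxidised (NaOH, H2O2) to 2-[(2S)-6-methoxy-2,8-dimethylchroman-2-yl]ethan-1-ol F6. Treatment with I2, PPh3 and imidazole (CH2Cl2) gives (2S)-2-(2-iodoethyl)-6-methoxy-2,8-dimethylchromane F7. Insertion of activated Zn dust (THF/N,N-dimethylacetamide, 40 °C) forms {2-[(2S)-6-methoxy-2,8-dimethylchroman-2-yl]ethyl}zinc iodide F8. This is coupled with vinyl iodide 12 under Pd(PPh3)4 catalysis in THF to give 14.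

Risk 3, step 8. Hydrolysis of the hindered (Z)-α-methyl enoate may be sluggish, and forcing it with heat and excess base invites base-mediated isomerisation of C7'=C8' towards the E acid or deconjugation. The fallback avoids hydrolysis by a reduction–oxidation detour; it sets out from 14 and comes back at 15. Reduction with i-Bu2AlH (CH2Cl2, −78 °C) should give (2Z,6E)-9-[(2R)-6-methoxy-2,8-dimethylchroman-2-yl]-2,6-dimethylnona-2,6-dien-1-ol F9. Dess–Martin oxidation buffered with NaHCO3 gives (2Z,6E)-9-[(2R)-6-methoxy-2,8-dimethylchroman-2-yl]-2,6-dimethylnona-2,6-dienal F10. This is oxidised at once under Pinnick conditions (NaClO2, NaH2PO4, 2-methylbut-2-ene in large excess, t-BuOH/H2O) to acid 15, the alkene scavenger protecting the electron-rich ring from hypochlorite.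

**Further compounds**

F1 | step 3 | (E)-4-(2-hydroxy-5-methoxy-3-methylphenyl)but-3-en-2-one | COc1cc(C)c(O)c(/C=C/C(C)=O)c1
F2 | step 3 | 4-(2-hydroxy-5-methoxy-3-methylphenyl)butan-2-one | COc1cc(C)c(O)c(CCC(C)=O)c1
F3 | step 3 | ethyl (E)-5-(2-hydroxy-5-methoxy-3-methylphenyl)-3-methylpent-2-enoate | CCOC(=O)/C=C(\C)CCc1cc(OC)cc(C)c1O
F4 | step 3 | (E)-5-(2-hydroxy-5-methoxy-3-methylphenyl)-3-methylpent-2-en-1-ol | OC/C=C(\C)CCc1cc(OC)cc(C)c1O
F5 | step 3 | (E)-5-(2-hydroxy-5-methoxy-3-methylphenyl)-3-methylpent-2-en-1-yl methyl carbonate | COC(=O)OC/C=C(\C)CCc1cc(OC)cc(C)c1O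
F6 | step 7 | 2-[(2S)-6-methoxy-2,8-dimethylchroman-2-yl]ethan-1-ol | COc1cc(C)c2c(c1)CC[C@@](C)(CCO)O2
F7 | step 7 | (2S)-2-(2-iodoethyl)-6-methoxy-2,8-dimethylchromane | COc1cc(C)c2c(c1)CC[C@@](C)(CCI)O2
F8 | step 7 | {2-[(2S)-6-methoxy-2,8-dimethylchroman-2-yl]ethyl}zinc iodide | COc1cc(C)c2c(c1)CC[C@@](C)(CC[Zn]I)O2
F9 | step 8 | (2Z,6E)-9-[(2R)-6-methoxy-2,8-dimethylchroman-2-yl]-2,6-dimethylnona-2,6-dien-1-ol | COc1cc(C)c2c(c1)CC[C@@](C)(CC/C=C(\C)CC/C=C(/C)CO)O2
F10 | step 8 | (2Z,6E)-9-[(2R)-6-methoxy-2,8-dimethylchroman-2-yl]-2,6-dimethylnona-2,6-dienal | COc1cc(C)c2c(c1)CC[C@@](C)(CC/C=C(\C)CC/C=C(/C)C=O)O2
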